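## Plan

1. Cuts (fatty-chain numbering, see remark): first C10–C11. Then the ring bond O–C9 is traded for O–C10, which turns the oxolane (O, C6, C7, C8, C9) into the six-membered cyclic enol ether O–C6–C7–C8–C9=C10. Then C9=C10 (metathesis), C7–O(acyl), C8–C9 and O–vinyl.
2. Enabling feature: the ring O, ring carbon C9 and the oxygenated exocyclic carbon C10 are contiguous. C10 can therefore start as a ring member (the enol ether carbon on O) and be pushed out as a formyl group when O shifts from C10 to an oxidised C9.
3. Forward order: epoxy alcohol → O-vinyl ether → C8–C9 bond → laurate → 3,4-dihydro-2H-pyran → oxidative contraction to the oxolane-2-carbaldehyde → C10–C11 bond with the nonenyl Grignard reagent.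
4. Stereochemistry: C6 and C7 come from one Sharpless kinetic-resolution epoxidation, and C7 is then inverted by laurate in a Mitsunobu reaction (erythro → threo). C9 comes from anti attack on the cis-2,3-disubstituted dihydropyran followed by an invertive 1,2-O shift. C10 comes from chelation-controlled addition.
5. No protecting group is used. The O-bound vinyl carbon on O6 ends as C10, the laurate goes onto the only free OH, and the C10 hydroxyl appears in the last step.

Key step: step 6

Remark: positions follow the chain numbering C1–C19 of the parent 6,9-epoxynonadec-18-ene-7,10-diol. C6 is the ring carbon with pentyl, C7 the ester carbon, C8 the ring CH2, C9 the ring carbon with the side chain, and C10 the carbinol carbon. The target is (6S,7S,9R,10R).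

## Route

Step 1
Reactants: 1 (±)-oct-1-en-3-ol
Product: 2 (1S)-1-[(2R)-oxiran-2-yl]hexan-1-ol
Conditions: Ti(OiPr)4 (10 mol %), L-(+)-DIPT (15 mol %), t-BuOOH (0.45 equiv), 4 Å MS, CH2Cl2, −20 °C
Reagents that add atoms: tert-butyl hydroperoxide, CC(C)(C)OO
Why: Sharpless kinetic-resolution epoxidation, in which the L-(+)-tartrate catalyst should epoxidise the (S)-alcohol of the racemate much faster than the (R)-alcohol and on the face that gives the erythro epoxy alcohol, so that C6 (S) and C7 (R) are set together and unreacted (R)-1 is removed by chromatography.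

Step 2
Reactants: 2 (1S)-1-[(2R)-oxiran-2-yl]hexan-1-ol
Product: 3 (2R)-2-[(1S)-1-(ethenyloxy)hexyl]oxirane
Conditions: Pd(OCOCF3)2 (2 mol %), 4,7-diphenyl-1,10-phenanthroline (2 mol %), Et3N (cat), n-BuOCH=CH2 (solvent), 75 °C
Reagents that add atoms: butyl vinyl ether, C=COCCCC
Why: Pd(II)-catalysed transfer vinylation (transetherification) exchanges O–H for O–CH=CH2 under weakly basic conditions that should leave the epoxide and both stereocentres untouched.

Step 3
Reactants: 3 (2R)-2-[(1S)-1-(ethenyloxy)hexyl]oxirane
Product: 4 (4R,5S)-5-(ethenyloxy)dec-1-en-4-ol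
Conditions: CH2=CHMgBr (1.5 equiv), CuI (10 mol %), THF, −40 → −10 °C; then H2O
Reagents that add atoms: vinylmagnesium bromide, C=C[Mg]Br
Why: Copper-catalysed Grignard opening of a terminal epoxide is an SN2 attack at the unsubstituted carbon C8, so it forms C8–C9 without touching C7, and the vinyl ether is inert to the organometallic reagent.

Step 4
Reactants: 4 (4R,5S)-5-(ethenyloxy)dec-1-en-4-ol; 5 dodecanoic acid (lauric acid)
Product: 6 (4S,5S)-5-(ethenyloxy)dec-1-en-4-yl dodecanoate
Conditions: PPh3, DIAD, toluene, 0 °C → rt
Reagents that add atoms: none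
Why: The Mitsunobu esterification displaces the activated C7 oxygen by laurate with SN2 inversion (7R → 7S), which turns the erythro C6/C7 pair into the required threo pair and places the ester on the only free hydroxyl.

Step 5
Reactants: 6 (4S,5S)-5-(ethenyloxy)dec-1-en-4-yl dodecanoate
Product: 7 (2S,3S)-2-pentyl-3,4-dihydro-2H-pyran-3-yl dodecanoate
Conditions: Grubbs II catalyst (10 mol %), 1,4-benzoquinone (10 mol %), toluene (5 mM), 70 °C, Ar sparge
Reagents that add atoms: none
Why: Ring-closing metathesis of an olefinic vinyl ether (enol ether–olefin RCM) should start at the unhindered terminal alkene and close the six-membered cyclic enol ether with loss of ethene, and no stereocentre takes part.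

Step 6
Reactants: 7 (2S,3S)-2-pentyl-3,4-dihydro-2H-pyran-3-yl dodecanoate
Product: 9 (2S,3S,5R)-5-formyl-2-pentyloxolan-3-yl dodecanoate, via iodonium hemiacetal tosylate 8 (not isolated)
Conditions: PhI(OH)OTs (1.1 equiv), MeCN–H2O 10:1, −20 → 0 °C, slow addition of 7; then aq NaHCO3
Reagents that add atoms: water, O
Why: PhI(OH)OTs adds as an iodine(III) electrophile to the nucleophilic enol ether carbon C9, water caps the resulting oxocarbenium ion at C10 to give 8, and in the chair of 8 that keeps the pentyl and phenyliodonio groups equatorial the C9–I bond lies antiperiplanar to the ring O–C10 bond, so that O migrates from C10 to C9 while iodobenzene leaves and the C10 hydroxyl collapses to the aldehyde. The closest known reaction type is the oxidative ring contraction of glycals and other 3,4-dihydro-2H-pyrans to 2,5-anhydroaldoses (tetrahydrofurfurals) with thallium(III) or iodine(III) oxidants, the enol ether counterpart of the contraction of pyranosides that carry an equatorial leaving group at C2. The oxolane closes by this 1,2-shift of the ring oxygen, which counts as a 5-exo-tet SN2 displacement at C9 and gives the same bond if 8 first opens to the hydroxy α-iodonio aldehyde. C9 is the only new stereocentre and is controlled by the substrate: the iodane should approach anti to the cis pentyl and acyloxy groups, the axial acyloxy group shielding the other face by a 1,3-diaxial contact as in additions to galactal, and the invertive oxygen shift then puts the formyl carbon trans to pentyl (9R). The step needs oxygen migration to outrun hydride shift, carbon shift, acyloxy participation, tosylate capture and acid-catalysed hydration of 7; with an equatorial nucleofuge only O and the C7–C8 bond are aligned and only the O shift leaves a stabilised cation, the laurate carbonyl cannot reach the rear of C9, the shift is intramolecular, and slow addition of 7 to the cold oxidant keeps free enol ether away from the acid that builds up. The enol ether is the only alkene in 7, which is why the terminal olefin is brought in one step later.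

Step 7
Reactants: 9 (2S,3S,5R)-5-formyl-2-pentyloxolan-3-yl dodecanoate; 10 9-bromonon-1-ene
Product: 12 (2S,3S,5R)-5-[(1R)-1-hydroxydec-9-en-1-yl]-2-pentyloxolan-3-yl dodecanoate, via non-8-enylmagnesium bromide 11 (not isolated)
Conditions: 10, Mg, Et2O, reflux; 9, MgBr2·OEt2 (3 equiv), CH2Cl2, −78 °C, then 11 (1.2 equiv), −78 °C; pH 7 buffer
Reagents that add atoms: none
Why: In this chelation-controlled Grignard addition magnesium should tie the aldehyde oxygen to the ring oxygen so that the nucleophile comes from the side of the C9 hydrogen and gives the threo (10R) carbinol, and at −78 °C the aldehyde should react far faster than the laurate ester.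

## Compound list

1 | (±)-oct-1-en-3-ol | C=CC(O)CCCCC | starting material
2 | (1S)-1-[(2R)-oxiran-2-yl]hexan-1-ol | CCCCC[C@H](O)[C@H]1CO1 | intermediate
3 | (2R)-2-[(1S)-1-(ethenyloxy)hexyl]oxirane | CCCCC[C@H](OC=C)[C@H]1CO1 | intermediate
4 | (4R,5S)-5-(ethenyloxy)dec-1-en-4-ol | CCCCC[C@H](OC=C)[C@H](O)CC=C | intermediate
5 | dodecanoic acid (lauric acid) | CCCCCCCCCCCC(=O)O | starting material
6 | (4S,5S)-5-(ethenyloxy)dec-1-en-4-yl dodecanoate | CCCCC[C@H](OC=C)[C@@H](OC(=O)CCCCCCCCCCC)CC=C | intermediate
7 | (2S,3S)-2-pentyl-3,4-dihydro-2H-pyran-3-yl dodecanoate | CCCCC[C@@H]1OC=CC[C@@H]1OC(=O)CCCCCCCCCCC | intermediate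
8 | [(3S,5S,6S)-5-(dodecanoyloxy)-2-hydroxy-6-pentyloxan-3-yl](phenyl)iodonium tosylate, anomeric centre undefined | CCCCC[C@@H]1OC(O)[C@@H]([I+]c2ccccc2)C[C@@H]1OC(=O)CCCCCCCCCCC.Cc1ccc(cc1)S(=O)(=O)[O-] | intermediate
9 | (2S,3S,5R)-5-formyl-2-pentyloxolan-3-yl dodecanoate | O=C[C@H]1C[C@H](OC(=O)CCCCCCCCCCC)[C@H](CCCCC)O1 | intermediate
10 | 9-bromonon-1-ene | C=CCCCCCCCBr | starting material
11 | non-8-enylmagnesium bromide | C=CCCCCCCC[Mg]Br | intermediate
12 | (2S,3S,5R)-5-[(1R)-1-hydroxydec-9-en-1-yl]-2-pentyloxolan-3-yl dodecanoate | C=CCCCCCCC[C@@H](O)[C@H]1C[C@H](OC(=O)CCCCCCCCCCC)[C@H](CCCCC)O1 | target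

Total step count: 7. Longest linear sequence: 7 steps (1 → 12).

## Steps most likely to fail

**Step 6.**
- What may go wrong: the iodane may attack both faces of the enol ether, which loses control at C9. The sulfonic acid that builds up may hydrate the enol ether. Tosylate may capture the iodonio centre before the oxygen shift.
- Fallback: it sets out from 7 and returns at 9, with an oxygen leaving group installed stepwise.
  - Epoxidation with dimethyldioxirane (acetone–CH2Cl2, 0 °C) on the face anti to the two substituents should give the 1,2-anhydro compound F1.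
  - Methanol opens F1 at C10 to the trans methyl glycoside F2. Any C9 epimer of F2 can be removed at the alcohol stage.
  - Tf2O and pyridine (CH2Cl2, −20 °C) give the equatorial triflate F3.
  - Warming F3 in 2,6-lutidine-buffered aqueous MeCN should bring about the classical solvolytic ring contraction of a pyranoside 2-sulfonate. Water then takes the methoxy oxocarbenium ion on to 9.

**Step 5.**
- What may go wrong: the ruthenium carbene may be trapped by the vinyl ether as an unreactive alkoxycarbene, and the terminal alkene may migrate before closure.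
- Fallback: it sets out from 3 and returns at 7, and it closes the ring by alkynol cycloisomerisation instead of metathesis.
  - Lithium acetylide–ethylenediamine (DMSO, rt) opens the epoxide to the alkynol F4.
  - A Mitsunobu reaction with 5 gives the inverted laurate F5.
  - PPTS in aqueous acetone removes the vinyl group to give the hydroxy alkyne F6.
  - A rhodium(I) vinylidene endo-cycloisomerisation ([Rh(cod)Cl]2, tris(4-fluorophenyl)phosphine, DMF, 85 °C) should close the O–C10 bond to 7.

**Step 7.**
- What may go wrong: chelation may be incomplete, which erodes facial selectivity at C10. The α-alkoxy aldehyde may be enolised, and the ester may be attacked.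
- Fallback: it sets out from 9 and returns at 12, and it sets C10 by reduction instead of addition.
  - Reagent 11 is added without regard to selectivity, which gives 12 together with the 10S epimer F7.
  - The mixture is oxidised with Dess–Martin periodinane (NaHCO3, CH2Cl2) to the ketone F8.
  - L-Selectride (THF, −78 °C) should reduce F8 under Felkin–Anh control to the threo alcohol 12 without touching the ester or the alkene.

## Further compounds

F1 | step 6 | (3S,4S)-3-pentyl-2,7-dioxabicyclo[4.1.0]heptan-4-yl dodecanoate, epoxide oxygen anti to pentyl and acyloxy | CCCCC[C@@H]1O[C@H]2O[C@H]2C[C@@H]1OC(=O)CCCCCCCCCCC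
F2 | step 6 | (2S,3S,5S,6S)-5-hydroxy-6-methoxy-2-pentyloxan-3-yl dodecanoate | CO[C@H]1O[C@@H](CCCCC)[C@@H](OC(=O)CCCCCCCCCCC)C[C@@H]1O
F3 | step 6 | (2S,3S,5S,6S)-6-methoxy-2-pentyl-5-[(trifluoromethanesulfonyl)oxy]oxan-3-yl dodecanoate | CO[C@H]1O[C@@H](CCCCC)[C@@H](OC(=O)CCCCCCCCCCC)C[C@@H]1OS(=O)(=O)C(F)(F)F
F4 | step 5 | (4R,5S)-5-(ethenyloxy)dec-1-yn-4-ol | CCCCC[C@H](OC=C)[C@H](O)CC#C
F5 | step 5 | (4S,5S)-5-(ethenyloxy)dec-1-yn-4-yl dodecanoate | CCCCC[C@H](OC=C)[C@@H](OC(=O)CCCCCCCCCCC)CC#C
F6 | step 5 | (4S,5S)-5-hydroxydec-1-yn-4-yl dodecanoate | CCCCC[C@H](O)[C@@H](OC(=O)CCCCCCCCCCC)CC#C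
F7 | step 7 | (2S,3S,5R)-5-[(1S)-1-hydroxydec-9-en-1-yl]-2-pentyloxolan-3-yl dodecanoate | C=CCCCCCCC[C@H](O)[C@H]1C[C@H](OC(=O)CCCCCCCCCCC)[C@H](CCCCC)O1
F8 | step 7 | (2S,3S,5R)-5-(dec-9-enoyl)-2-pentyloxolan-3-yl dodecanoate | C=CCCCCCCCC(=O)[C@H]1C[C@H](OC(=O)CCCCCCCCCCC)[C@H](CCCCC)O1
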